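Time was what J followed in the two earlier runs; the charge of Q seemed to do little. J is the complex with two exchanged, made from G in a closed, stirred flask with L held, and I had to say what [J] stands at after 8.0 h for 4 charges of Q.

| setting | north-west | east | Friday's | Monday's | Sunday's | Wednesday's |
|---|---|---|---|---|---|---|
| G | 0.82 M | 0.82 M | 0.82 M | 0.82 M | 0.82 M | 0.82 M |
| Q | 0.51 M | 1.2 M | 0.400 M | 0.800 M | 1.50 M | 3.00 M |
| L | 200 mM (held) | 200 mM (held) | 200 mM (held) | 200 mM (held) | 200 mM (held) | 200 mM (held) |
| remark | run made earlier | run made earlier |  |  |  |  |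
| time |  |  | 8.0 h | 8.0 h | 8.0 h | 8.0 h |

- north-west (time / h: J / %): 1.00: 0; 2.50: 1.0; 3.00: 2.2; 5.00: 3.6; 6.00: 4.9
- east (time / h: J / %): 0.417: 0.1; 0.833: 0; 1.50: 0.7; 3.00: 1.8; 6.00: 4.9

(standard deviation of a reading: 0.3 percentage points)

- at the start none of L is in solution
- "hardly changes" means that all values lie within two and a half points (for a concentration: within two and a half percent of the largest)

- [J] at the end for Friday's, Monday's, Sunday's, Wednesday's, in this order
- how the row runs (falls, then rises / hardly changes / rises all the way / falls all the way / rises, then falls)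

I reckoned with the rate r = d[J]/dt. At the start r could not be told from zero: J read 0 % at 1.00 h in the north-west run and 0 % at 0.833 h in the east run. The mean of r over the whole north-west run was 6.70 mM h⁻¹. From 3.00 h to 6.00 h it was 7.38 mM h⁻¹ there and 8.47 mM h⁻¹ in the east run, which held 2.35 times the Q. Slowing by Q would have put the east figure lower, but the east run over the north-west run read 1.15, and the two readings at 3.00 h differ by 0.4 percentage points, against a scatter of 0.3 points on each. So I read r as zero order in Q and took the average of the two, 7.93 mM h⁻¹, as the late mean rate s.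

Both runs read 0.0402 M at 6.00 h, so s over the remaining 2.00 h gave me 0.0560 M at each charge. To check the error of a mean, I put the whole-run mean in its place: that gave 0.0536 M, a gap of 2.40 mM, or 0.3 points of the G charged, the size of one reading's scatter.

The forecast said 0.059 M at each charge, shape hardly changes, on the reading that “Q has no measurable effect on J formation in this range”. My figure stood lower by 3.00 mM, in the same flat row.

The flasks gave 0.0546 M, 0.0546 M, 0.0546 M and 0.0546 M: hardly changes.

    G + E → Q + D (k = 0.0180 M⁻¹ min⁻¹)
    D + E → Q + J (k = 0.00390 M⁻¹ min⁻¹)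
    J + E → Q + X (k = 0.0180 M⁻¹ min⁻¹)
    L ⇌ E, rate k4*(csat - [E]) (kL = 0.0760 min⁻¹)
    G ⇌ Z (K = 0.710, k = 0.00350 min⁻¹)

In these equations Q stands on no left-hand side, and at 8.00 h Friday's held G 19.4 % and D 49.7 %, as Wednesday's did with 19.4 % and 49.7 %, though Q stood at 258 % and 121 % of own charge. Wednesday's J was 2.79 % of the G charged at 4.00 h; s carried from there to 8.0 h gives 0.0546 M, and Wednesday's flask held 0.0546 M.

(The earlier runs and the new flask stem from a simulated flask from invented constants.)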